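- If target stops while starting material is still there, count it in molar, not in percent.
- Here is what you are asked, and what you have.

| setting | ash | cedar | Monday's | Friday's | Saturday's | Tuesday's | Sunday's |
|---|---|---|---|---|---|---|---|
| starting material | 0.078 M | 1.2 M | 0.10 M | 0.20 M | 0.40 M | 0.80 M | 1.5 M |
| transfer agent | 0.030 M | 0.030 M | 0.0300 M | 0.0300 M | 0.0300 M | 0.0300 M | 0.0300 M |
| gas | 58 mM (held) | 58 mM (held) | 58 mM (held) | 58 mM (held) | 58 mM (held) | 58 mM (held) | 58 mM (held) |
| initiator | 5 mM | 5 mM | 5.0 mM | 5.0 mM | 5.0 mM | 5.0 mM | 5.0 mM |
| remark | run made earlier | run made earlier |  |  |  |  |  |
| time |  |  | 2.5 min | 2.5 min | 2.5 min | 2.5 min | 2.5 min |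

- ash (time / min: target / %): 0.167: 14; 0.500: 46; 0.833: 73; 1.33: 91; 2.00: 91; 2.50: 89
- cedar (time / min: target / %): 0.167: 2; 0.500: 3; 0.833: 4; 1.33: 7; 2.00: 6; 2.50: 7

(each reading ± 1.5 percentage points)

- in percentages every species weighs as the starting material in it: one ended chains counts as two
- for target the crystals are counted in
- as a solid, counted per litre of solution: crystals
- at the start none of partner is dissolved
- steps thought possible: crystals <-> target; partner + first chain carrier -> target + second chain carrier; starting material + second chain carrier -> by-product + first chain carrier; 2 first chain carrier -> ended chains; initiator -> 2 initiating radical; transfer agent + first chain carrier -> side product + idle radical; gas <-> partner; starting material + initiating radical -> capped initiator + first chain carrier; 2 idle radical -> ended radicals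
- "hardly changes" means that all values lie within two and a half points (for a concentration: within two and a half percent of the largest)

- amount of target at the end, in percent of the starting material charged for Monday's, Friday's, Saturday's, Tuesday's, Sunday's, in this order
- the course of these numbers from the first flask to the last (falls all the way / rises all the way / hardly changes / rises, then falls / falls, then rises)

- The runs justify the molar count. At 0.500 min, ash holds 0.0359 M of target and cedar 0.0360 M, though cedar was charged with 15.4 times the starting material. So, as a reading, the rate is zero order in starting material.
- For a bound from below, take cedar's last three readings. Their mean gives 0.0800 M, which cedar has been seen to make, as a reading.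
- For an upper end, an estimate and not a strict bound, take the highest plateau reading in ash, 91%. That leaves 9.00% of the starting material lost.
- Suppose each chain loses one starting material. Then a chain, in the usual term the kinetic chain length, makes 10.1 target.
- Each initiator gives two radicals, so the charge starts at most 0.0100 M of chains.
- Multiply the two and you have the chain estimate, your reckoned molar target from one charge of initiator: 0.101 M.
- Divide by each charge. Your reckoning puts Friday's between 40.0% and 50.6%, Saturday's between 20.0% and 25.3%, Tuesday's between 10.0% and 12.6%, and Sunday's between 5.33% and 6.74%.
- Monday's charge of 0.10 M is smaller than this estimate, so starting material is the limiting reagent there. Its bracket runs from 80.0% to about the ash share, 91%.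
- The forecast gives 78%, 40%, 20%, 10% and 5.3%, falls all the way, from “a ceiling of about 0.08 M, independent of concentration”, which puts it on your lower bound, with Monday's just under it.
- The flasks give 91.2%, 50.1%, 25.1%, 12.5% and 6.68%, falls all the way.
- Counted in molar, Sunday's holds 0.100 M and Saturday's 0.100 M at the asked time, against the chain estimate of 0.101 M.

    crystals ⇌ target, rate k1*(cs1 - [target]) while solid is left; crystals form when [target] > cs1 (solubility = 25.0 mM, k = 0.590 s⁻¹)
    partner + first chain carrier → target + second chain carrier (k = 7.50 × 10⁶ M⁻¹ s⁻¹)
    starting material + second chain carrier → by-product + first chain carrier (k = 2.00 × 10⁵ M⁻¹ s⁻¹)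
    2 first chain carrier → ended chains (k = 1.10 × 10⁹ M⁻¹ s⁻¹)
    initiator → 2 initiating radical (k = 0.0190 s⁻¹)
    transfer agent + first chain carrier → side product + idle radical (kL = 1.40 × 10⁶ M⁻¹ s⁻¹)
    gas ⇌ partner, rate k7*(csat - [partner]) (kL = 0.210 s⁻¹)
    starting material + initiating radical → capped initiator + first chain carrier (k = 3.50 × 10⁶ M⁻¹ s⁻¹)
    2 idle radical → ended radicals (k = 1.60 × 10⁷ M⁻¹ s⁻¹)

- Sunday's target stays near that estimate because of the transfer step: take that step out of Sunday's flask and target comes to 99.4% instead of 6.68%. With the step in place, the first chain carrier is handed over to the idle radical after a short chain. In Sunday's flask, 92.7% of the starting material is still there at the end.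

Readings and results were generated by integration from invented constants, noise included.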